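## Retrosynthetic overview

1. The target comes from its tris-TBS ether (TBS = tert-butyldimethylsilyl) by buffered fluoride, and that flavanone from a (2S)-4-methoxyflavan by DDQ oxidation of the C4 methyl ether.
2. The feature used is ring C: O1 (on C8a) and the ortho benzylic carbon C4, which sits at the carbonyl oxidation level, are bridged by the C2–C3 unit that carries ring B. Ring C is therefore cut at O1–C2 and C3–C4 into a 4-methoxy ortho-quinone methide (salicylaldehyde plus trimethyl orthoformate) and 4-silyloxystyrene, joined by a chiral phosphoric acid-catalysed oxa-[4+2] reaction that sets C2.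
3. The salicylaldehyde comes from ortho-formylation of a prenylphenol, made by aromatic Claisen rearrangement of a 1,1-dimethylallyl ether of 3,5-bis(silyloxy)-4-methylphenol, itself made by C–H borylation/oxidation of bis-silylated 2-methylresorcinol.
4. Ring order: rings A and B are bought intact; ring C is the only ring formed (step 8).

Key step: step 8

Assumption: the route is written for the enantiomer of the phosphoric acid that delivers the (2S) product; the sense of induction of this new reaction cannot be predicted with confidence, and the choice is fixed in a test run. C4 of the cycloadduct is left undefined because it is erased in step 9.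

## Route

Step 1
Reactants: 1 2-methylresorcinol
Product: 2 1,3-bis(tert-butyldimethylsilyloxy)-2-methylbenzene
Conditions: TBSCl (2.4 equiv), imidazole (5 equiv), DMF, rt
Reagents that add atoms: tert-butyldimethylsilyl chloride, CC(C)(C)[Si](C)(C)Cl
Why: Imidazole-promoted silylation of both phenols (standard TBS protection) should proceed cleanly since no other nucleophilic site is present.

Step 2
Reactants: 2 1,3-bis(tert-butyldimethylsilyloxy)-2-methylbenzene
Product: 4 3,5-bis(tert-butyldimethylsilyloxy)-4-methylphenol, via pinacol arylboronate 3 (not isolated)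
Conditions: [Ir(OMe)(cod)]2 (1.5 mol %), 4,4'-di-tert-butyl-2,2'-bipyridine (3 mol %), B2pin2 (1.0 equiv), THF, 80 °C; then Oxone (2KHSO5·KHSO4·K2SO4), acetone/H2O, rt, 10 min
Reagents that add atoms: bis(pinacolato)diboron, CC1(C)OB(OC1(C)C)B1OC(C)(C)C(C)(C)O1 (boron of 3); potassium peroxymonosulfate, [K+].[O-]S(=O)(=O)OO (oxygen of 4)
Why: Sterically governed iridium-catalysed aromatic C–H borylation (Ishiyama–Miyaura–Hartwig) should take the only ring C–H not ortho to a substituent (para to the methyl group), and brief ipso-oxidation of the C–B bond by peroxymonosulfate should give the phenol without loss of the aryl silyl ethers.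

Step 3
Reactants: 5 2-methylbut-3-en-2-ol
Product: 6 tert-butyl 2-methylbut-3-en-2-yl carbonate
Conditions: n-BuLi, THF, −78 °C; Boc2O, −78 °C to rt
Reagents that add atoms: di-tert-butyl dicarbonate, CC(C)(C)OC(=O)OC(=O)OC(C)(C)C
Why: Alkoxycarbonylation of the lithium tertiary alkoxide with Boc2O gives the mixed carbonate needed as a π-allyl precursor.

Step 4
Reactants: 4 3,5-bis(tert-butyldimethylsilyloxy)-4-methylphenol; 6 tert-butyl 2-methylbut-3-en-2-yl carbonate
Product: 7 1,3-bis(tert-butyldimethylsilyloxy)-2-methyl-5-(2-methylbut-3-en-2-yloxy)benzene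
Conditions: Pd(PPh3)4 (3 mol %), THF, 0 °C
Reagents that add atoms: none
Why: Tsuji–Trost O-allylation: zerovalent palladium ionises the tertiary carbonate with loss of CO2, the tert-butoxide formed deprotonates the phenol, and at low temperature the phenoxide should attack the more substituted terminus of the 1,1-dimethyl-π-allyl complex to give the tertiary (reverse-prenyl) ether.

Step 5
Reactants: 7 1,3-bis(tert-butyldimethylsilyloxy)-2-methyl-5-(2-methylbut-3-en-2-yloxy)benzene
Product: 8 3,5-bis(tert-butyldimethylsilyloxy)-4-methyl-2-(3-methylbut-2-enyl)phenol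
Conditions: Eu(fod)3 (10 mol %; fod = 6,6,7,7,8,8,8-heptafluoro-2,2-dimethyl-3,5-octanedionate), CHCl3, 50 °C
Reagents that add atoms: none
Why: Aromatic Claisen ([3,3]-sigmatropic) rearrangement of the 1,1-dimethylallyl aryl ether, accelerated by the gem-dimethyl group and the mild Lewis acid, should deliver the prenyl group to one of the two equivalent ortho carbons and tautomerise to the phenol.

Step 6
Reactants: 8 3,5-bis(tert-butyldimethylsilyloxy)-4-methyl-2-(3-methylbut-2-enyl)phenol
Product: 9 2-hydroxy-4,6-bis(tert-butyldimethylsilyloxy)-5-methyl-3-(3-methylbut-2-enyl)benzaldehyde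
Conditions: MgCl2, Et3N, (CH2O)n, THF, reflux
Reagents that add atoms: paraformaldehyde (formaldehyde units), C=O
Why: Magnesium-phenoxide-directed ortho-formylation (Casnati–Skattebøl) delivers formaldehyde within the chelate to the only free ortho carbon and oxidises the hydroxymethyl intermediate by hydride transfer to a second formaldehyde, under conditions neutral to the prenyl group and the silyl ethers.

Step 7
Reactants: 10 4-acetoxystyrene
Product: 12 4-(tert-butyldimethylsilyloxy)styrene, via sodium 4-vinylphenoxide 11 (not isolated)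
Conditions: NaOMe (1.05 equiv), THF, 0 °C; then TBSCl (1.3 equiv), 0 °C to rt
Reagents that add atoms: tert-butyldimethylsilyl chloride, CC(C)(C)[Si](C)(C)Cl
Why: Methoxide transesterification (Zemplén-type deacetylation) frees the phenoxide, which is silylated in the same flask so that polymerisation-prone 4-vinylphenol is never handled.

Step 8
Reactants: 9 2-hydroxy-4,6-bis(tert-butyldimethylsilyloxy)-5-methyl-3-(3-methylbut-2-enyl)benzaldehyde; 12 4-(tert-butyldimethylsilyloxy)styrene; 13 trimethyl orthoformate
Product: 16 (2S)-5,7-bis(tert-butyldimethylsilyloxy)-2-[4-(tert-butyldimethylsilyloxy)phenyl]-4-methoxy-6-methyl-8-(3-methylbut-2-enyl)chromane (C4 epimers), via dimethyl acetal 14 (not isolated), via 4-methoxy ortho-quinone methide 15 (not isolated)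
Conditions: TRIP [3,3'-bis(2,4,6-triisopropylphenyl)-1,1'-binaphthyl-2,2'-diyl hydrogen phosphate] (10 mol %, the enantiomer that gives the 2S configuration), HC(OMe)3 (3 equiv), PhMe, rt; then 12 (2.5 equiv), 0 °C to rt
Reagents that add atoms: none
Why: Proposed new method: the chiral phosphoric acid catalyses acetalisation of 9 by 13 and ionisation of acetal 14 with loss of methanol to the 4-methoxy ortho-quinone methide 15 (the conjugate base of a ring-A-stabilised oxocarbenium ion), which stays hydrogen-bonded or ion-paired to the phosphate while the CH2 terminus of styrene 12 bonds to the methide carbon (C3–C4) and the benzylic carbon is captured by the quinone methide oxygen (O1–C2), either in one asynchronous inverse-electron-demand oxa-[4+2] step or by Prins-type addition followed by collapse of the 4-silyloxybenzyl cation onto the phenol oxygen, rearomatisation of ring A driving the reaction. The closest known reactions are the achiral Lewis- or Brønsted-acid-catalysed three-component coupling of salicylaldehydes, trimethyl orthoformate and styrenes to 2-aryl-4-methoxychromans and the chiral phosphoric acid-catalysed [4+2] cycloadditions of ortho-quinone methides (from ortho-hydroxybenzyl alcohols) with electron-rich alkenes. Ring C closes by intermolecular [4+2] annulation, four atoms (O1, C8a, C4a, C4) coming from the quinone methide and two (C2, C3) from the styrene, with O1–C2 bond formation as the ring-closing event in the stepwise limit. C2 is set by catalyst control alone, the phosphate bound at the quinone methide oxygen and flanked by its 2,4,6-triisopropylphenyl groups shielding one face of the heterodiene and of the derived benzylic cation so that (2S) results, whereas C4 should form mainly cis to the C2 aryl group by endo approach or equilibration of the labile benzylic ether and is immaterial because step 9 erases it. The step needs regioselectivity (aryl at C2), secured by the polarity match of the nucleophilic styrene CH2 with the electrophilic methide carbon; the right oxygen as O1, secured because only the hydroxyl next to the prenyl group is free in 9; and chemoselectivity over the prenyl alkene and silyl ethers, secured by the higher nucleophilicity and excess of 12 and by the low acidity of the catalyst, which should neither cyclise the prenyl group onto the hydroxyl nor polymerise the styrene.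

Step 9
Reactants: 16 (2S)-5,7-bis(tert-butyldimethylsilyloxy)-2-[4-(tert-butyldimethylsilyloxy)phenyl]-4-methoxy-6-methyl-8-(3-methylbut-2-enyl)chromane (C4 epimers)
Product: 17 (2S)-5,7-bis(tert-butyldimethylsilyloxy)-2-[4-(tert-butyldimethylsilyloxy)phenyl]-6-methyl-8-(3-methylbut-2-enyl)chroman-4-one
Conditions: DDQ (1.3 equiv), CH2Cl2/pH 7 phosphate buffer (10:1), 0 °C
Reagents that add atoms: water, O
Why: DDQ oxidation of an electron-rich benzylic ether (as in oxidative benzyl ether cleavage and DDQ functionalisation of C4 in 5,7-dioxygenated flavans): hydride abstraction from C4, activated by its methoxy group and by ring A with oxygens ortho and para, gives an oxocarbenium ion that water converts through the hemiketal into the ketone with loss of methanol, so both C4 epimers converge while the less hydridic C2–H is left alone.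

Step 10
Reactants: 17 (2S)-5,7-bis(tert-butyldimethylsilyloxy)-2-[4-(tert-butyldimethylsilyloxy)phenyl]-6-methyl-8-(3-methylbut-2-enyl)chroman-4-one
Product: 18 6-methyl-8-prenylnaringenin, (2S)-5,7-dihydroxy-2-(4-hydroxyphenyl)-6-methyl-8-(3-methylbut-2-enyl)chroman-4-one
Conditions: TBAF (3.6 equiv), AcOH (4 equiv), THF, 0 °C
Reagents that add atoms: none
Why: Fluoride-mediated cleavage of the three aryl silyl ethers, buffered with acetic acid so that the phenols stay protonated and base-induced opening of ring C to the chalcone (retro-oxa-Michael), which would racemise C2, is avoided, while the prenyl group sees no strong acid.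

## Compound list

1 | 2-methylresorcinol | Cc1c(O)cccc1O | starting material
2 | 1,3-bis(tert-butyldimethylsilyloxy)-2-methylbenzene | Cc1c(O[Si](C)(C)C(C)(C)C)cccc1O[Si](C)(C)C(C)(C)C | intermediate
3 | 2-[3,5-bis(tert-butyldimethylsilyloxy)-4-methylphenyl]-4,4,5,5-tetramethyl-1,3,2-dioxaborolane | Cc1c(O[Si](C)(C)C(C)(C)C)cc(B2OC(C)(C)C(C)(C)O2)cc1O[Si](C)(C)C(C)(C)C | intermediate (not isolated)
4 | 3,5-bis(tert-butyldimethylsilyloxy)-4-methylphenol | Cc1c(O[Si](C)(C)C(C)(C)C)cc(O)cc1O[Si](C)(C)C(C)(C)C | intermediate
5 | 2-methylbut-3-en-2-ol | CC(C)(O)C=C | starting material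
6 | tert-butyl 2-methylbut-3-en-2-yl carbonate | C=CC(C)(C)OC(=O)OC(C)(C)C | intermediate
7 | 1,3-bis(tert-butyldimethylsilyloxy)-2-methyl-5-(2-methylbut-3-en-2-yloxy)benzene | C=CC(C)(C)Oc1cc(O[Si](C)(C)C(C)(C)C)c(C)c(O[Si](C)(C)C(C)(C)C)c1 | intermediate
8 | 3,5-bis(tert-butyldimethylsilyloxy)-4-methyl-2-(3-methylbut-2-enyl)phenol | CC(C)=CCc1c(O)cc(O[Si](C)(C)C(C)(C)C)c(C)c1O[Si](C)(C)C(C)(C)C | intermediate
9 | 2-hydroxy-4,6-bis(tert-butyldimethylsilyloxy)-5-methyl-3-(3-methylbut-2-enyl)benzaldehyde | CC(C)=CCc1c(O[Si](C)(C)C(C)(C)C)c(C)c(O[Si](C)(C)C(C)(C)C)c(C=O)c1O | intermediate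
10 | 4-acetoxystyrene | CC(=O)Oc1ccc(C=C)cc1 | starting material
11 | sodium 4-vinylphenoxide | [Na+].[O-]c1ccc(C=C)cc1 | intermediate (not isolated)
12 | 4-(tert-butyldimethylsilyloxy)styrene | C=Cc1ccc(O[Si](C)(C)C(C)(C)C)cc1 | intermediate
13 | trimethyl orthoformate | COC(OC)OC | starting material
14 | 2-(dimethoxymethyl)-3,5-bis(tert-butyldimethylsilyloxy)-4-methyl-6-(3-methylbut-2-enyl)phenol | CC(C)=CCc1c(O[Si](C)(C)C(C)(C)C)c(C)c(O[Si](C)(C)C(C)(C)C)c(C(OC)OC)c1O | intermediate (not isolated)
15 | 6-(methoxymethylidene)-3,5-bis(tert-butyldimethylsilyloxy)-4-methyl-2-(3-methylbut-2-enyl)cyclohexa-2,4-dien-1-one | CC(C)=CCC1=C(O[Si](C)(C)C(C)(C)C)C(C)=C(O[Si](C)(C)C(C)(C)C)C(=COC)C1=O | intermediate (not isolated)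
16 | (2S)-5,7-bis(tert-butyldimethylsilyloxy)-2-[4-(tert-butyldimethylsilyloxy)phenyl]-4-methoxy-6-methyl-8-(3-methylbut-2-enyl)chromane, C4 epimers | CC(C)=CCc1c(O[Si](C)(C)C(C)(C)C)c(C)c(O[Si](C)(C)C(C)(C)C)c2c1O[C@H](c1ccc(O[Si](C)(C)C(C)(C)C)cc1)CC2OC | intermediate
17 | (2S)-5,7-bis(tert-butyldimethylsilyloxy)-2-[4-(tert-butyldimethylsilyloxy)phenyl]-6-methyl-8-(3-methylbut-2-enyl)chroman-4-one | CC(C)=CCc1c(O[Si](C)(C)C(C)(C)C)c(C)c(O[Si](C)(C)C(C)(C)C)c2c1O[C@H](c1ccc(O[Si](C)(C)C(C)(C)C)cc1)CC2=O | intermediate
18 | 6-methyl-8-prenylnaringenin, (2S)-5,7-dihydroxy-2-(4-hydroxyphenyl)-6-methyl-8-(3-methylbut-2-enyl)chroman-4-one | CC(C)=CCc1c(O)c(C)c(O)c2c1O[C@H](c1ccc(O)cc1)CC2=O | target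

## Step count and risks

Total step count: 10. Longest linear sequence: 8 steps (steps 1, 2, 4, 5, 6, 8, 9, 10).

Steps most likely to fail:

**Step 8 (key step).** The heavily donor-substituted quinone methide may react only sluggishly with the styrene under so weak an acid. Enantiofacial discrimination may be poor because the styrene offers no hydrogen-bonding handle. Acid-induced ionisation of the product at C2 could also erode the configuration. Fallback, from 9, 12 and 13, returning at 17: the three components are combined with an achiral acid (Sc(OTf)3, 5 mol %, CH2Cl2, 0 °C), the known racemic form of the reaction, to give through 14 and 15 the racemic 4-methoxyflavan F1. DDQ in wet CH2Cl2 as in step 9 gives the racemic tris-silyl flavanone F2. Kinetic resolution by Noyori-type asymmetric transfer hydrogenation (RuCl(p-cymene)[(R,R)-TsDPEN], HCO2H/Et3N, EtOAc, rt, stopped near half conversion) should reduce the (2R)-ketone, for which catalyst-controlled hydride delivery and the substrate preference for the 2,4-cis alcohol coincide, to the (2R,4R)-flavan-4-ol F3. The unreacted (2S)-ketone 17 is separated by chromatography; the ligand enantiomer is confirmed by a test run.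

**Step 9.** Hydride abstraction may compete at the benzylic-allylic CH2 of the prenyl group, or the C4 epimer whose C4–H is poorly aligned with ring A may oxidise slowly. Fallback, from 16, returning at 17: solvolysis of the benzylic methyl ether (PPTS, THF/H2O, 40 °C; SN1 through the ring-A-stabilised cation) gives the (2S)-flavan-4-ol F4 as a mixture of C4 epimers. This is oxidised with Dess–Martin periodinane (NaHCO3, CH2Cl2, 0 °C to rt) to 17; no hydride abstraction is involved, so the prenyl group is not at risk.

**Step 6.** Formylation at a carbon flanked by the hydroxyl and a bulky silyloxy group may be slow, with diarylmethane formation or partial silyl loss on prolonged heating. Fallback, from 8, returning at 9: Vilsmeier–Haack formylation (POCl3, DMF, MeCN, 0 °C), in which the small chloroiminium electrophile attacks the only free ring carbon (ortho and para to oxygen), gives the aryl iminium chloride F5. This is hydrolysed with aqueous NaOAc to 9.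

## Further compounds

F1 | step 8 | racemic 5,7-bis(tert-butyldimethylsilyloxy)-2-[4-(tert-butyldimethylsilyloxy)phenyl]-4-methoxy-6-methyl-8-(3-methylbut-2-enyl)chromane | CC(C)=CCc1c(O[Si](C)(C)C(C)(C)C)c(C)c(O[Si](C)(C)C(C)(C)C)c2c1OC(c1ccc(O[Si](C)(C)C(C)(C)C)cc1)CC2OC
F2 | step 8 | racemic 5,7-bis(tert-butyldimethylsilyloxy)-2-[4-(tert-butyldimethylsilyloxy)phenyl]-6-methyl-8-(3-methylbut-2-enyl)chroman-4-one | CC(C)=CCc1c(O[Si](C)(C)C(C)(C)C)c(C)c(O[Si](C)(C)C(C)(C)C)c2c1OC(c1ccc(O[Si](C)(C)C(C)(C)C)cc1)CC2=O
F3 | step 8 | (2R,4R)-5,7-bis(tert-butyldimethylsilyloxy)-2-[4-(tert-butyldimethylsilyloxy)phenyl]-6-methyl-8-(3-methylbut-2-enyl)chroman-4-ol | CC(C)=CCc1c(O[Si](C)(C)C(C)(C)C)c(C)c(O[Si](C)(C)C(C)(C)C)c2c1O[C@@H](c1ccc(O[Si](C)(C)C(C)(C)C)cc1)C[C@H]2O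
F4 | step 9 | (2S)-5,7-bis(tert-butyldimethylsilyloxy)-2-[4-(tert-butyldimethylsilyloxy)phenyl]-6-methyl-8-(3-methylbut-2-enyl)chroman-4-ol, C4 epimers | CC(C)=CCc1c(O[Si](C)(C)C(C)(C)C)c(C)c(O[Si](C)(C)C(C)(C)C)c2c1O[C@H](c1ccc(O[Si](C)(C)C(C)(C)C)cc1)CC2O
F5 | step 6 | N-[[2-hydroxy-4,6-bis(tert-butyldimethylsilyloxy)-5-methyl-3-(3-methylbut-2-enyl)phenyl]methylidene]-N-methylmethanaminium chloride | CC(C)=CCc1c(O[Si](C)(C)C(C)(C)C)c(C)c(O[Si](C)(C)C(C)(C)C)c(C=[N+](C)C)c1O.[Cl-]
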